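## Structural features

Myrrhanone B is a bicyclic C30 triterpenoid acid: a decalin (ring A = C1–C5, C10; ring B = C5–C10) that carries at C9 a C13 chain (C11–C23, numbering used for all intermediates) with two methylene groups, three E-trisubstituted alkenes (C13=C14, C17=C18, C21=C22) and a terminal (E)-2-methyl-2-enoic acid (C23). Ring A holds the C3 ketone next to the C4 gem-dimethyl group. Ring B holds the tertiary alcohol C8 (CH3, OH), the side-chain methine C9 and the quaternary C10 (CH3), so the four stereocentres C5, C10, C9 and C8 form an unbroken row. Read literally, the SMILES gives 5S, 8R, 9R, 10S: H-5, CH3-10, the C9 chain and CH3-8 lie on one face (β), OH-8 on the other (α), so the decalin is cis-fused, the 5-epimer of the trans skeleton that a chair–chair cyclization of an all-E polyene gives; the route rests on this reading. Fragile groups are the tertiary alcohol (dehydration, and ether formation onto C12 if C12 becomes electrophilic), the acid-sensitive trisubstituted alkenes, the enolizable ketone and the conjugated acid. The real difficulty is the cis ring fusion with the quaternary C10, next to a C9 that is too hindered for intermolecular C–C bond formation and whose substituent must be cis to CH3-10 while OH-8 is trans. The key step exploits the fact that C3 (carbonyl carbon of ring A) and C8 (oxygen-bearing carbon of ring B) can be joined by an extra bond while C1–C10 is left open: this folds the decalin into a bicyclo[2.2.2]oct-5-ene (bridgeheads C5 and C8; bridges C3–C4, C6–C7, C9=C10) with a vinyl carbinol at C3, whose [3,3] shift can only give the cis-fused rings. All four methyl groups and the ketone of the core then map onto 2,4,6-trimethylphenol plus one methyl group.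

## Logic of the disconnections

29 ⇒ 27 (through 28). No skeletal bond is cut: the C23 carboxyl group and the C3 carbonyl group are both taken back to carbinols. Reason: neither a ketone nor an enoic acid survives the carbanion chemistry that joins the halves. Gain: one oxidation at the end serves both ends of the molecule. Demand: the oxidant must spare the tertiary C8–OH and three trisubstituted alkenes, and 27 must come from 26 by loss of one silyl group.

26 ⇒ 17 + 23 (through 25 and 24). Cut: C11–C12. Reason: C12 is a primary allylic carbon (a good electrophile) and C11 can carry a sulfonyl group that is removed afterwards; every alkene geometry of the chain is bought ready-made. Gain: C30 splits into two C15 halves, one of them (23) without a stereocentre. Demand: C-alkylation of a sulfonyl carbanion next to two lithium alkoxides, substitution without allylic transposition, and desulfonylation that leaves the alkenes alone.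

17 ⇒ 15 (through 16). Cut: the C8–O bond (with the C7–H bond). Reason: a tertiary alcohol next to C9 is best made from the C7=C8 alkene, which is exactly what a sigmatropic delivery of C11 leaves behind. Gain: one stereocentre and the polar group are removed. Demand: oxygen must arrive on the α face, anti to the C9 substituent, and hydride must open at C7.

15 ⇒ 11 (through 14, 13, 12). Cut: C9–C11. Reason: C9 lies between quaternary C10 and C8; an oxygen on C7 can hand the carbon over within the molecule by a [3,3] shift and fixes its face. Gain: the C9 centre is traded for the C7 carbinol centre of a compound with three stereocentres and no chain. Demand: a 7β oxygen, and an acyl group that loses CO2 so that C11 arrives as the sulfone needed above.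

11 ⇒ 7 (through 10, 9, 8), the key disconnection. Cut: C1–C10; drawn in its place: a C3–C8 bond that the target does not have. Reason: in the resulting cage the vinyl group on C3 can reach C10 only on the face that makes H-5 and CH3-10 cis. Gain: the cis-fused decalin with its quaternary centre becomes a bicyclo[2.2.2]octenone, a Diels–Alder adduct. Demand: vinyl group syn to the C9=C10 bridge, and a [3,3] shift that forms a quaternary carbon.

7 ⇒ 3 + 5 (through 6). Cut: C2–C3 (vinyl addition), then C5–C6 and C7–C8 (cycloaddition). Reason: the cage is the adduct of a cyclohexa-2,4-dienone and an enol ether, and the enol ether oxygen is the C7 oxygen needed later. Gain: three stereocentres from two flat components. Demand: alkoxy carbon bonded to the methyl-bearing diene terminus, alkoxy group endo, and face control by the auxiliary in 5.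

3 ⇒ 1; 5 ⇒ 4; 23 ⇒ 18 (through 19–22). Cut: one C–CH3 bond of the gem-dimethyl group (C-methylation of a phenoxide); the O–vinyl bond; the C23–O bond and the acetate/bromide exchange at C12. Gain: all three components come from commercial materials. Demand: C- over O-methylation, and allylic oxidation only at the terminal E-methyl group.

## Other disconnections considered

Alternative 1: cut C4–C5 and C9–C10 together with the C8–O bond, the first idea for any polypodane. The forward step is a cation–olefin bicyclization of the epoxy triene A1, a (2E,6Z,10S)-10,11-epoxyfarnesyl sulfone, with a Lewis acid such as SnCl4, to the diol A2 (the 3β-epimer of the carbinol reached in the chosen route). The all-E isomer gives the trans fusion by anti addition across each alkene, so the cis target needs the 6Z isomer and a ring B closure that outruns conformational relaxation of the tertiary C10 cation. Nothing in A1 secures that, and capture of the C8 cation by water competes with proton loss to three alkenes. Two of the four stereocentres would rest on kinetic luck, whereas the chosen plan fixes the fusion by geometry at a similar step count.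

Alternative 2: cut C5–C10 and C8–C9. The forward step is an intramolecular Diels–Alder reaction of the acyclic triene A3 (an (E)-enoate tied through C1–C4 to a 1-silyloxy-1-methyl diene) to the cis-decalin A4, closing both rings and setting C5, C10, C9 and C8 at once. The required product needs the ester-exo, tether-endo transition state and a diene terminus C8 whose methyl group points inward. The endo preference, Lewis acid catalysis and the stable enol ether geometry all point the other way (trans fusion or the 8-epimer). More convergent on paper, but none of its selectivities is enforced by the substrate, and C6=C7 must still be reduced.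

Alternative 3: cut C5–C6 and C9–C10. The forward step is an intermolecular Diels–Alder reaction of the cyclic dienophile A5 (ring A as a 2-methyl enone, C5=C10) with the diene A6, giving a cis fusion by suprafacial addition in the adduct A7. The 1-alkyl and 2-methyl groups of A6 direct to opposite regiochemistry, the dienophile carbon C5 is neopentyl, and the endo rule puts C11 trans to CH3-10, as drawn in A7 (the 9-epimer). Afterwards the C1 oxygen must be removed and C8 hydrated with face control, and there is no handle for absolute configuration. More steps and weaker control than the chosen route.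

Key step: step 5

Remark on step 3: the sense of induction by the auxiliary is assumed (vinyl ether reacting in its s-trans conformation, aryl group shielding one face); if the 7R adduct predominated, the R enantiomer of 4 would be used, and the diastereomeric adducts are separable in either case.

Remark on epimers: the C3 carbinol centre (from step 10) and the C11 sulfone centre (from step 15) are carried as mixtures because both are destroyed later; their SMILES carry no descriptor at these atoms.

## Steps

Step 1
Reactants: 1 2,4,6-trimethylphenol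
Product: 3 2,4,6,6-tetramethylcyclohexa-2,4-dien-1-one, via sodium 2,4,6-trimethylphenoxide 2 (not isolated)
Conditions: NaH, toluene, 0 °C to rt; MeI, 110 °C (sealed tube), dark
Reagents that add atoms: iodomethane, CI
Why: C-alkylation of an ambident phenoxide (alkylative dearomatization); the tight sodium ion pair in a non-polar solvent shields oxygen and steers MeI to the ortho carbon, and the blocked dienone cannot rearomatize. The anisole and the para-dienone are separated.

Step 2
Reactants: 4 (S)-1-(2,4,6-triisopropylphenyl)ethanol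
Product: 5 (S)-1-(2,4,6-triisopropylphenyl)ethyl vinyl ether
Conditions: vinyl acetate, [Ir(cod)Cl]2 (1 mol %), Na2CO3, toluene, 100 °C
Reagents that add atoms: vinyl acetate, CC(=O)OC=C
Why: iridium-catalysed transfer vinylation of an alcohol by vinyl acetate; the carbinol C–O bond is not broken, so the S centre is retained.

Step 3
Reactants: 3 2,4,6,6-tetramethylcyclohexa-2,4-dien-1-one; 5 (S)-1-(2,4,6-triisopropylphenyl)ethyl vinyl ether
Product: 6 (1S,4S,7S)-1,3,3,5-tetramethyl-7-[(1S)-1-(2,4,6-triisopropylphenyl)ethoxy]bicyclo[2.2.2]oct-5-en-2-one (alkoxy group syn to the C5=C6 bridge)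
Conditions: 5 (2 equiv), toluene, BHT (cat.), 120 °C (sealed tube), dark; chromatography
Reagents that add atoms: none
Why: Diels–Alder reaction with inverse electron demand between a cyclohexa-2,4-dienone and an enol ether; the nucleophilic CH2 terminus bonds to the unsubstituted δ-carbon of the dienone (target C5) and the alkoxy carbon to the methyl-bearing α-carbon (target C8), with the alkoxy group endo. The aryl group of the auxiliary shields one face of the vinyl ether, which sets C7 and with it both bridgeheads; minor diastereomers are removed.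

Step 4
Reactants: 6 (1S,4S,7S)-1,3,3,5-tetramethyl-7-[(1S)-1-(2,4,6-triisopropylphenyl)ethoxy]bicyclo[2.2.2]oct-5-en-2-one
Product: 7 (1S,2S,4S,7S)-2-ethenyl-1,3,3,5-tetramethyl-7-[(1S)-1-(2,4,6-triisopropylphenyl)ethoxy]bicyclo[2.2.2]oct-5-en-2-ol (vinyl group syn to the C5=C6 bridge)
Conditions: CH2=CHMgBr, THF, −78 °C to 0 °C; then H2O
Reagents that add atoms: vinylmagnesium bromide, C=C[Mg]Br
Why: Grignard 1,2-addition to a non-enolizable ketone; bicyclo[2.2.2]oct-5-en-2-ones are attacked from the side of the C=C bridge because the saturated bridge turns hydrogens toward the carbonyl group. This places the vinyl group syn to the alkene, as the [3,3] shift requires.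

Step 5
Reactants: 7 (1S,2S,4S,7S)-2-ethenyl-1,3,3,5-tetramethyl-7-[(1S)-1-(2,4,6-triisopropylphenyl)ethoxy]bicyclo[2.2.2]oct-5-en-2-ol
Product: 10 (4aR,7S,8aS)-1,1,4a,6-tetramethyl-7-[(1S)-1-(2,4,6-triisopropylphenyl)ethoxy]-3,4,4a,7,8,8a-hexahydronaphthalen-2(1H)-one (cis-fused decalin), via potassium alkoxide of the vinyl carbinol 8 (not isolated), via potassium enolate of the decalin ketone 9 (not isolated)
Conditions: KH, 18-crown-6, THF, 0 °C to 66 °C; then H2O
Reagents that add atoms: none
Why: KH with 18-crown-6 gives the free alkoxide 8, whose oxyanion weakens the C3–C8 bond, and the 1,5-diene C1=C2–C3–C8–C9=C10 undergoes an anionic oxy-Cope ([3,3] sigmatropic) rearrangement in which C1–C10 forms while C3–C8 breaks, giving enolate 9 and, after protonation at C2, ketone 10. The closest known reaction type is the anionic oxy-Cope rearrangement of 2-vinylbicyclo[2.2.2]oct-5-en-2-ols to cis-fused octalones. Ring A is closed by the sigmatropic C1–C10 bond formation through the boat-like six-centre transition state that the cage imposes; ring B is not closed but released from the bicycle as the C3–C8 bridge opens. The new quaternary centre C10 is controlled by the cage: the vinyl group hangs from C3 on the C3–C4 bridge and can reach C10 only on the face of the C9=C10 bridge turned toward that bridge, the face on which C4 is already bound to C5, so C1 and C4 end up cis on ring B and H-5 is cis to CH3-10. C5 and C7 are carried over unchanged, and the bridgehead C8 becomes an alkene carbon of C8=C9. The step needs the vinyl group syn to the C9=C10 bridge (set in step 4) and a [3,3] pathway faster than heterolytic cleavage of the alkoxide; the methyl group on C8 and the allylic nature of the breaking bond lower the barrier, and C3 has no enolizable neighbour that could open another base-induced path. Only one 1,5-diene is present, so there is no regiochemical choice.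

Step 6
Reactants: 10 (4aR,7S,8aS)-1,1,4a,6-tetramethyl-7-[(1S)-1-(2,4,6-triisopropylphenyl)ethoxy]-3,4,4a,7,8,8a-hexahydronaphthalen-2(1H)-one
Product: 11 (4aR,7S,8aS)-7-hydroxy-1,1,4a,6-tetramethyl-3,4,4a,7,8,8a-hexahydronaphthalen-2(1H)-one
Conditions: CF3CO2H, CH2Cl2, 0 °C; aq. NaHCO3 work-up
Reagents that add atoms: none
Why: acidolysis of a 1-arylethyl ether; ionization at the benzylic carbon (the cation loses a proton to the styrene) should be faster than at the allylic C7–O bond, so the C7 oxygen and its configuration stay.

Step 7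
Reactants: 11 (4aR,7S,8aS)-7-hydroxy-1,1,4a,6-tetramethyl-3,4,4a,7,8,8a-hexahydronaphthalen-2(1H)-one
Product: 12 7β-O-[(p-tolylsulfonyl)acetyl] ester of 11
Conditions: TsCH2CO2H, DIC, DMAP (cat.), CH2Cl2, 0 °C to rt
Reagents that add atoms: 2-(4-methylphenylsulfonyl)acetic acid, Cc1ccc(cc1)S(=O)(=O)CC(=O)O
Why: carbodiimide esterification of a secondary allylic alcohol; no stereocentre is touched.

Step 8
Reactants: 12 7β-O-[(p-tolylsulfonyl)acetyl] ester of 11
Product: 15 (4aS,5S,8aS)-1,1,4a,6-tetramethyl-5-[(4-methylphenyl)sulfonylmethyl]-3,4,4a,5,8,8a-hexahydronaphthalen-2(1H)-one (C11 β on C9; C7=C8 alkene), via silyl ketene acetal 13 (not isolated), via trimethylsilyl 2-sulfonylcarboxylate 14 (not isolated)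
Conditions: N,O-bis(trimethylsilyl)acetamide, KOAc (cat.), toluene, 110 °C
Reagents that add atoms: none
Why: decarboxylative Claisen rearrangement of an allylic sulfonylacetate: silylation gives ketene acetal 13, an Ireland–Claisen [3,3] shift across C7–C8=C9 gives 14, and acetate-induced desilylation and loss of CO2 leave the C11 sulfone. C9 is set by suprafacial 1,3-transfer of chirality from C7: the 7β oxygen delivers C11 to the β face, cis to CH3-10.

Step 9
Reactants: 15 (4aS,5S,8aS)-1,1,4a,6-tetramethyl-5-[(4-methylphenyl)sulfonylmethyl]-3,4,4a,5,8,8a-hexahydronaphthalen-2(1H)-one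
Product: 16 7α,8α-epoxy-4,4,8β,10β-tetramethyl-9β-[(p-tolylsulfonyl)methyl]-5βH-decalin-3-one
Conditions: mCPBA, CH2Cl2, 0 °C
Reagents that add atoms: 3-chloroperoxybenzoic acid, OOC(=O)c1cccc(Cl)c1
Why: Prilezhaev epoxidation of the trisubstituted C7=C8 alkene; the peracid should come from the α face, anti to the CH2Ts group on the neighbouring C9, which A(1,2) strain with CH3-8 holds pseudoaxial. This sets C8 (O α, CH3 β).

Step 10
Reactants: 16 7α,8α-epoxy-4,4,8β,10β-tetramethyl-9β-[(p-tolylsulfonyl)methyl]-5βH-decalin-3-one
Product: 17 4,4,8β,10β-tetramethyl-9β-[(p-tolylsulfonyl)methyl]-5βH-decalin-3ξ,8α-diol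
Conditions: LiBHEt3, THF, 0 °C to rt; then H2O
Reagents that add atoms: none
Why: SN2 hydride opening of the epoxide at the less substituted C7 leaves the tertiary 8α-alcohol with retention at C8; the C3 ketone is reduced in the same operation, which protects C3 from n-BuLi in step 15. Sulfones are inert to this hydride.

Step 11
Reactants: 18 (2E,6E)-farnesyl acetate
Product: 19 (2E,6E,10E)-12-hydroxy-3,7,11-trimethyldodeca-2,6,10-trien-1-yl acetate
Conditions: SeO2 (cat.), t-BuOOH, salicylic acid (cat.), CH2Cl2, rt
Reagents that add atoms: tert-butyl hydroperoxide, CC(C)(C)OO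
Why: allylic oxidation by SeO2 (ene reaction, then [2,3] shift) is selective for the E-methyl group of the terminal alkene, and the allylic acetate deactivates C2=C3; the [2,3] step gives the E alcohol.

Step 12
Reactants: 19 (2E,6E,10E)-12-hydroxy-3,7,11-trimethyldodeca-2,6,10-trien-1-yl acetate
Product: 20 (2E,6E,10E)-12-(tert-butyldimethylsilyloxy)-3,7,11-trimethyldodeca-2,6,10-trien-1-yl acetate
Conditions: TBSCl, imidazole, DMF, rt
Reagents that add atoms: tert-butyldimethylsilyl chloride, CC(C)(C)[Si](C)(C)Cl
Why: silylation of a primary allylic alcohol; the ether survives organolithium base and sodium amalgam.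

Step 13
Reactants: 20 (2E,6E,10E)-12-(tert-butyldimethylsilyloxy)-3,7,11-trimethyldodeca-2,6,10-trien-1-yl acetate
Product: 21 (2E,6E,10E)-12-(tert-butyldimethylsilyloxy)-3,7,11-trimethyldodeca-2,6,10-trien-1-ol
Conditions: K2CO3 (cat.), MeOH, rt
Reagents that add atoms: none
Why: base-catalysed transesterification removes the acetate; the silyl ether is stable to methanolic carbonate.

Step 14
Reactants: 21 (2E,6E,10E)-12-(tert-butyldimethylsilyloxy)-3,7,11-trimethyldodeca-2,6,10-trien-1-ol
Product: 23 (2E,6E,10E)-1-bromo-12-(tert-butyldimethylsilyloxy)-3,7,11-trimethyldodeca-2,6,10-triene, via allylic mesylate 22 (not isolated)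
Conditions: MsCl, Et3N, THF, −40 °C; then LiBr, THF, 0 °C
Reagents that add atoms: lithium bromide, [Li+].[Br-]
Why: mesylation and SN2 displacement by bromide at the primary allylic carbon; low temperature avoids allylic transposition and E/Z isomerization.

Step 15
Reactants: 17 4,4,8β,10β-tetramethyl-9β-[(p-tolylsulfonyl)methyl]-5βH-decalin-3ξ,8α-diol; 23 (2E,6E,10E)-1-bromo-12-(tert-butyldimethylsilyloxy)-3,7,11-trimethyldodeca-2,6,10-triene
Product: 25 17 carrying at C11 the (2E,6E,10E)-12-(tert-butyldimethylsilyloxy)-3,7,11-trimethyldodeca-2,6,10-trienyl group (C11 epimers), via trilithiated sulfone 24 (not isolated)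
Conditions: n-BuLi (3.1 equiv), THF–DMPU, −78 °C to −30 °C; then 23, −78 °C to 0 °C
Reagents that add atoms: none
Why: alkylation of an α-sulfonyl carbanion; n-BuLi removes both OH protons and then the C11–H, and the soft carbanion attacks the primary allylic bromide by SN2 while the hindered lithium alkoxides do not. This forms the C11–C12 bond; no ring stereocentre is affected.

Step 16
Reactants: 25 17 carrying at C11 the (2E,6E,10E)-12-(tert-butyldimethylsilyloxy)-3,7,11-trimethyldodeca-2,6,10-trienyl group
Product: 26 23-O-tert-butyldimethylsilyl ether of the 3ξ,8α,23-triol 27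
Conditions: Na(Hg) (5 % Na), Na2HPO4, MeOH–THF, −20 °C
Reagents that add atoms: none
Why: reductive desulfonylation by electron transfer; the C11 carbanion is protonated by methanol. The sulfone is homoallylic, so C13=C14 cannot shift, and the silyl ether and isolated alkenes are inert.

Step 17
Reactants: 26 23-O-tert-butyldimethylsilyl ether of the 3ξ,8α,23-triol 27
Product: 27 (13E,17E,21E)-3ξ,8α,23-trihydroxy compound (3-deoxo-3-hydroxy, 23-alcohol analogue of the target)
Conditions: Bu4NF, THF, rt
Reagents that add atoms: none
Why: fluoride cleavage of the silyl ether; nothing else in the molecule is fluoride-labile.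

Step 18
Reactants: 27 (13E,17E,21E)-3ξ,8α,23-trihydroxy compound
Product: 28 (13E,17E,21E)-8α-hydroxy-3-oxo-23-aldehyde (enal)
Conditions: Dess–Martin periodinane (2.5 equiv), CH2Cl2, 0 °C to rt
Reagents that add atoms: none
Why: Dess–Martin oxidation takes the secondary C3 carbinol to the ketone and the primary allylic alcohol to the E-enal in one operation; the tertiary C8 alcohol cannot be oxidized, and both C3 epimers converge.

Step 19
Reactants: 28 (13E,17E,21E)-8α-hydroxy-3-oxo-23-aldehyde
Product: 29 myrrhanone B
Conditions: NaClO2, NaH2PO4, 2-methyl-2-butene, t-BuOH–H2O, rt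
Reagents that add atoms: sodium chlorite, [Na+].[O-]Cl=O
Why: Pinnick oxidation of the enal to the enoic acid; 2-methyl-2-butene traps HOCl so the trisubstituted alkenes survive, and the E geometry and all stereocentres are untouched.

## Compound list

1 | 2,4,6-trimethylphenol | Cc1cc(C)c(O)c(C)c1 | starting material
2 | sodium 2,4,6-trimethylphenoxide | Cc1cc(C)c([O-])c(C)c1.[Na+] | intermediate (not isolated)
3 | 2,4,6,6-tetramethylcyclohexa-2,4-dien-1-one | CC1=CC(C)=CC(C)(C)C1=O | intermediate
4 | (S)-1-(2,4,6-triisopropylphenyl)ethanol | C[C@H](O)c1c(C(C)C)cc(C(C)C)cc1C(C)C | starting material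
5 | (S)-1-(2,4,6-triisopropylphenyl)ethyl vinyl ether | C=CO[C@@H](C)c1c(C(C)C)cc(C(C)C)cc1C(C)C | intermediate
6 | (1S,4S,7S)-1,3,3,5-tetramethyl-7-[(1S)-1-(2,4,6-triisopropylphenyl)ethoxy]bicyclo[2.2.2]oct-5-en-2-one | CC1=C[C@]2(C)C(=O)C(C)(C)[C@H]1C[C@@H]2O[C@@H](C)c3c(C(C)C)cc(C(C)C)cc3C(C)C | intermediate
7 | (1S,2S,4S,7S)-2-ethenyl-1,3,3,5-tetramethyl-7-[(1S)-1-(2,4,6-triisopropylphenyl)ethoxy]bicyclo[2.2.2]oct-5-en-2-ol | CC1=C[C@]2(C)[C@](O)(C=C)C(C)(C)[C@H]1C[C@@H]2O[C@@H](C)c3c(C(C)C)cc(C(C)C)cc3C(C)C | intermediate
8 | potassium alkoxide of 7 | CC1=C[C@]2(C)[C@]([O-])(C=C)C(C)(C)[C@H]1C[C@@H]2O[C@@H](C)c3c(C(C)C)cc(C(C)C)cc3C(C)C.[K+] | intermediate (not isolated)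
9 | potassium enolate (C2=C3) of 10 | CC1=C[C@@]2(C)CC=C([O-])C(C)(C)[C@H]2C[C@@H]1O[C@@H](C)c3c(C(C)C)cc(C(C)C)cc3C(C)C.[K+] | intermediate (not isolated)
10 | (4aR,7S,8aS)-1,1,4a,6-tetramethyl-7-[(1S)-1-(2,4,6-triisopropylphenyl)ethoxy]-3,4,4a,7,8,8a-hexahydronaphthalen-2(1H)-one (cis-fused; H-5, CH3-10, O-7 all β) | CC1=C[C@@]2(C)CCC(=O)C(C)(C)[C@H]2C[C@@H]1O[C@@H](C)c3c(C(C)C)cc(C(C)C)cc3C(C)C | intermediate
11 | (4aR,7S,8aS)-7-hydroxy-1,1,4a,6-tetramethyl-3,4,4a,7,8,8a-hexahydronaphthalen-2(1H)-one | CC1=C[C@@]2(C)CCC(=O)C(C)(C)[C@H]2C[C@@H]1O | intermediate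
12 | 7β-O-[(p-tolylsulfonyl)acetyl] ester of 11 | CC1=C[C@@]2(C)CCC(=O)C(C)(C)[C@H]2C[C@@H]1OC(=O)CS(=O)(=O)c3ccc(C)cc3 | intermediate
13 | trimethylsilyl ketene acetal of 12 (ketene acetal geometry not defined) | CC1=C[C@@]2(C)CCC(=O)C(C)(C)[C@H]2C[C@@H]1OC(O[Si](C)(C)C)=CS(=O)(=O)c3ccc(C)cc3 | intermediate (not isolated)
14 | trimethylsilyl 2-(p-tolylsulfonyl)carboxylate after the [3,3] shift (C11 epimers) | CC1=CC[C@@H]2C(C)(C)C(=O)CC[C@]2(C)[C@H]1C(C(=O)O[Si](C)(C)C)S(=O)(=O)c3ccc(C)cc3 | intermediate (not isolated)
15 | (4aS,5S,8aS)-1,1,4a,6-tetramethyl-5-[(4-methylphenyl)sulfonylmethyl]-3,4,4a,5,8,8a-hexahydronaphthalen-2(1H)-one | CC1=CC[C@@H]2C(C)(C)C(=O)CC[C@]2(C)[C@H]1CS(=O)(=O)c3ccc(C)cc3 | intermediate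
16 | 7α,8α-epoxy-4,4,8β,10β-tetramethyl-9β-[(p-tolylsulfonyl)methyl]-5βH-decalin-3-one | C[C@@]12O[C@@H]1C[C@@H]3C(C)(C)C(=O)CC[C@]3(C)[C@H]2CS(=O)(=O)c4ccc(C)cc4 | intermediate
17 | 4,4,8β,10β-tetramethyl-9β-[(p-tolylsulfonyl)methyl]-5βH-decalin-3ξ,8α-diol | C[C@@]1(O)CC[C@@H]2C(C)(C)C(O)CC[C@]2(C)[C@H]1CS(=O)(=O)c3ccc(C)cc3 | intermediate
18 | (2E,6E)-farnesyl acetate | CC(C)=CCC/C(C)=C/CC/C(C)=C/COC(C)=O | starting material
19 | (2E,6E,10E)-12-hydroxy-3,7,11-trimethyldodeca-2,6,10-trien-1-yl acetate | CC(=O)OC/C=C(C)/CC/C=C(C)/CC/C=C(C)/CO | intermediate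
20 | (2E,6E,10E)-12-(tert-butyldimethylsilyloxy)-3,7,11-trimethyldodeca-2,6,10-trien-1-yl acetate | CC(=O)OC/C=C(C)/CC/C=C(C)/CC/C=C(C)/CO[Si](C)(C)C(C)(C)C | intermediate
21 | (2E,6E,10E)-12-(tert-butyldimethylsilyloxy)-3,7,11-trimethyldodeca-2,6,10-trien-1-ol | OC/C=C(C)/CC/C=C(C)/CC/C=C(C)/CO[Si](C)(C)C(C)(C)C | intermediate
22 | methanesulfonate of 21 | CS(=O)(=O)OC/C=C(C)/CC/C=C(C)/CC/C=C(C)/CO[Si](C)(C)C(C)(C)C | intermediate (not isolated)
23 | (2E,6E,10E)-1-bromo-12-(tert-butyldimethylsilyloxy)-3,7,11-trimethyldodeca-2,6,10-triene | BrC/C=C(C)/CC/C=C(C)/CC/C=C(C)/CO[Si](C)(C)C(C)(C)C | intermediate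
24 | trilithio derivative of 17 (O-3, O-8, C-11) | C[C@@]1([O-])CC[C@@H]2C(C)(C)C([O-])CC[C@]2(C)[C@H]1[CH-]S(=O)(=O)c3ccc(C)cc3.[Li+].[Li+].[Li+] | intermediate (not isolated)
25 | C11-alkylated sulfone: 17 carrying the C12–C23 chain at C11 (C11 epimers, 23-OTBS) | C[C@@]1(O)CC[C@@H]2C(C)(C)C(O)CC[C@]2(C)[C@H]1C(C/C=C(C)/CC/C=C(C)/CC/C=C(C)/CO[Si](C)(C)C(C)(C)C)S(=O)(=O)c3ccc(C)cc3 | intermediate
26 | 23-O-TBS ether of the (13E,17E,21E)-3ξ,8α,23-triol | C[C@@]1(O)CC[C@@H]2C(C)(C)C(O)CC[C@]2(C)[C@H]1CC/C=C(C)/CC/C=C(C)/CC/C=C(C)/CO[Si](C)(C)C(C)(C)C | intermediate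
27 | (13E,17E,21E)-3ξ,8α,23-triol | C[C@@]1(O)CC[C@@H]2C(C)(C)C(O)CC[C@]2(C)[C@H]1CC/C=C(C)/CC/C=C(C)/CC/C=C(C)/CO | intermediate
28 | (13E,17E,21E)-8α-hydroxy-3-oxo-23-aldehyde | C[C@@]1(O)CC[C@@H]2C(C)(C)C(=O)CC[C@]2(C)[C@H]1CC/C=C(C)/CC/C=C(C)/CC/C=C(C)/C=O | intermediate
29 | myrrhanone B (5S,8R,9R,10S as given) | C/C(=C\CC/C(C)=C/CC[C@@H]1[C@@]2(C)CCC(=O)C(C)(C)[C@H]2CC[C@@]1(C)O)CC/C=C(\C)C(=O)O | target

## Step count and least certain steps

Total: 19 steps. Longest linear sequence: 14 steps (steps 1, 3–10 and 15–19, from 1); step 2 and steps 11–14 are side branches.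

**Step 5 (key step).** The [3,3] shift must create the quaternary C10 from a trisubstituted alkene carbon and may be slow. At the temperature then needed, heterolytic cleavage of the alkoxide (loss of the allyl unit as an anion, or retro-addition of the vinyl group) can compete and return ring-opened or devinylated material. Fallback, from 7 back to 10: the free alcohol 7 is submitted to a photocatalytic alkoxy-radical ring expansion ([Ir(dF(CF3)ppy)2(5,5′-d(CF3)bpy)]PF6, 2,4,6-collidine, CH2Cl2, blue light). Proton-coupled electron transfer gives the C3 alkoxy radical, β-scission of C3–C8 gives the allyl-stabilized radical and the vinyl ketone, and the allyl terminus C10 adds to C1 (six-membered ring closure, tether anchored on the α face of C5, hence cis). Reduction and protonation of the α-keto radical then give 10. This replaces the concerted anionic shift by a radical fragmentation–recombination and makes no new compound (F0).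

**Step 3.** The hindered dienone may react sluggishly, and at the temperature required the bulky auxiliary may give poor facial selectivity or erode the endo preference, so the yield of the single diastereomer 6 could be low. Fallback, from 3 back to 11: the cycloaddition is run with tert-butyldimethyl(vinyloxy)silane to give the racemic endo silyloxy bicyclooctenone F1. Vinylmagnesium bromide then gives the racemic vinyl carbinol F2, KH/18-crown-6 the racemic silyloxy cis-decalin ketone F3, and Bu4NF the racemic alcohol, that is 11 together with its enantiomer F4. Lipase-catalysed acetylation (Burkholderia cepacia lipase, vinyl acetate, t-BuOMe) should convert the 7R alcohol F4 into its acetate F5 and leave 11 (7S), in line with the usual preference of this enzyme for secondary alcohols with one large (C8) and one medium (C6) neighbour. 11 re-enters at step 7, so a resolution replaces auxiliary control.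

**Step 8.** The sigmatropic shift has to form C9–C11 next to the quaternary C10; ionization of the allylic ester (elimination to a diene) or premature decarboxylation without rearrangement may win. Fallback, from 11 back to 16: Johnson–Claisen rearrangement (triethyl orthoacetate, cat. propionic acid, 140 °C, neutral and more forcing) gives the ethyl ester F6, and LiOH gives the acid F7. Its Barton ester F8 (N-hydroxypyridine-2-thione, DCC) is photolysed with di-p-tolyl disulfide to the C11 p-tolyl sulfide F9 (radical decarboxylative sulfenylation). mCPBA (3 equiv) then oxidizes sulfur to the sulfone and epoxidizes C7=C8, giving 16. C11 is thus introduced as part of a two-carbon unit and trimmed by radical chemistry.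

**Step 9.** Facial selectivity may be poor or inverted, because the α face of C7=C8 lies on the concave side of the cis-decalin (axial C1) while the β face is blocked only by the C9 substituent. Fallback, from 15 back to 17, for the case that electrophiles prefer the β face: NBS in aqueous acetone forms the β-bromonium ion, and water opens it at the tertiary C8 from the α face to give the 7β-bromo-8α-hydroxy ketone F10. Bu3SnH/AIBN removes bromine to give the 8α-hydroxy ketone F11, and NaBH4 reduces C3 to give 17. Anti hydroxybromination and radical debromination thus turn the unwanted face preference into the required 8α-alcohol.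

## Further compounds

F0 | step 5 | none | none
F1 | step 3 | racemic (1S*,4S*,7S*)-7-(tert-butyldimethylsilyloxy)-1,3,3,5-tetramethylbicyclo[2.2.2]oct-5-en-2-one (one enantiomer drawn) | CC1=C[C@]2(C)C(=O)C(C)(C)[C@H]1C[C@@H]2O[Si](C)(C)C(C)(C)C
F2 | step 3 | racemic 2-ethenyl-7-(tert-butyldimethylsilyloxy)-1,3,3,5-tetramethylbicyclo[2.2.2]oct-5-en-2-ol (one enantiomer drawn) | CC1=C[C@]2(C)[C@](O)(C=C)C(C)(C)[C@H]1C[C@@H]2O[Si](C)(C)C(C)(C)C
F3 | step 3 | racemic 7β-(tert-butyldimethylsilyloxy) analogue of 10 (one enantiomer drawn) | CC1=C[C@@]2(C)CCC(=O)C(C)(C)[C@H]2C[C@@H]1O[Si](C)(C)C(C)(C)C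
F4 | step 3 | enantiomer of 11, (4aS,7R,8aR) | CC1=C[C@]2(C)CCC(=O)C(C)(C)[C@@H]2C[C@H]1O
F5 | step 3 | acetate of F4 | CC1=C[C@]2(C)CCC(=O)C(C)(C)[C@@H]2C[C@H]1OC(C)=O
F6 | step 8 | ethyl ester from Johnson–Claisen rearrangement of 11 (C9β–CH2CO2Et, C7=C8) | CC1=CC[C@@H]2C(C)(C)C(=O)CC[C@]2(C)[C@H]1CC(=O)OCC
F7 | step 8 | carboxylic acid from F6 | CC1=CC[C@@H]2C(C)(C)C(=O)CC[C@]2(C)[C@H]1CC(=O)O
F8 | step 8 | Barton ester of F7 | CC1=CC[C@@H]2C(C)(C)C(=O)CC[C@]2(C)[C@H]1CC(=O)ON3C=CC=CC3=S
F9 | step 8 | C11 p-tolyl sulfide | CC1=CC[C@@H]2C(C)(C)C(=O)CC[C@]2(C)[C@H]1CSc3ccc(C)cc3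
F10 | step 9 | 7β-bromo-8α-hydroxy ketone sulfone | C[C@@]1(O)[C@@H](Br)C[C@@H]2C(C)(C)C(=O)CC[C@]2(C)[C@H]1CS(=O)(=O)c3ccc(C)cc3
F11 | step 9 | 8α-hydroxy ketone sulfone | C[C@@]1(O)CC[C@@H]2C(C)(C)C(=O)CC[C@]2(C)[C@H]1CS(=O)(=O)c3ccc(C)cc3
A1 | alternative 1 | (2E,6Z,10S)-10,11-epoxyfarnesyl p-tolyl sulfone | Cc1ccc(cc1)S(=O)(=O)C/C=C(C)/CC/C=C(C)\CC[C@@H]1OC1(C)C
A2 | alternative 1 | 3β-epimer of 17 (3β,8α-diol sulfone) | C[C@@]1(O)CC[C@@H]2C(C)(C)[C@@H](O)CC[C@]2(C)[C@H]1CS(=O)(=O)c3ccc(C)cc3
A3 | alternative 2 | ethyl (2E,6S,8E,10E)-6,11-bis(tert-butyldimethylsilyloxy)-3,7,7-trimethyldodeca-2,8,10-trienoate | CCOC(=O)/C=C(C)/CC[C@H](O[Si](C)(C)C(C)(C)C)C(C)(C)/C=C/C=C(C)/O[Si](C)(C)C(C)(C)C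
A4 | alternative 2 | cis-fused intramolecular Diels–Alder adduct (3β,8α-bis-silyloxy, C6=C7, 9β-CO2Et) | CCOC(=O)[C@@H]1[C@@]2(C)CC[C@H](O[Si](C)(C)C(C)(C)C)C(C)(C)[C@H]2C=C[C@@]1(C)O[Si](C)(C)C(C)(C)C
A5 | alternative 3 | 3-methoxy-4,4,6-trimethylcyclohexa-2,5-dien-1-one | COC1=CC(=O)C(C)=CC1(C)C
A6 | alternative 3 | (E)-3-methylpenta-2,4-dien-1-yl p-tolyl sulfone | C=C/C(C)=C/CS(=O)(=O)c1ccc(C)cc1
A7 | alternative 3 | endo adduct of A5 and A6 (cis-fused, C11 trans to CH3-10; racemic, one enantiomer drawn) | COC1=CC(=O)[C@]2(C)[C@H](CS(=O)(=O)c3ccc(C)cc3)C(C)=CC[C@@H]2C1(C)C
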